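The bicyclo[4.3.1]decane core is cut at the bond between the oxygenated one-carbon bridge (C10) and the allylic bridgehead (C9). The feature used is the homoallylic alcohol array C10(O)–C9–C1(=CH2), which lies in both the six-membered and the seven-membered ring and is the retron of a carbonyl-ene reaction. A Me2AlCl-promoted transannular carbonyl-ene reaction of a cyclonona-1,4-diene dialdehyde closes both rings, sets C9 and C10 and creates the exocyclic methylene in one operation. The nine-membered precursor is built from (S)-citronellal by an organocatalytic nitro-Michael addition, methallylboration, a second nitro-Michael addition and ring-closing metathesis.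

Key step: step 13

Skeleton numbering used below: C1 = ring carbon that ends as the exocyclic-methylene carbon (methyl-bearing alkene carbon in the precursors); C2 = ring CH2; C3 = CH–O; C4 = CH bearing the side chain; C5 = bridgehead next to C4; C6 = formyl-bearing alkene carbon; C7 = alkene CH; C8 = allylic CH2; C9 = bridgehead next to C1; C10 = bridging CH–O; C11 = side-chain methine. In this numbering the target is 3S,4R,5R,9R,10S,11S.

Remark: ring-closing metathesis is assumed to give the (Z)-C1=C9 alkene; the key step erases this stereoelement, and the Z isomer places the C1 methyl group on the side needed for hydrogen transfer.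

Step 1
Reactants: 1 2,2-dimethoxyacetaldehyde; 2 nitromethane
Product: 3 3,3-dimethoxy-1-nitropropan-2-ol (racemic)
Conditions: K2CO3 (cat.), THF/H2O, 0 °C to rt
Reagents that add atoms: none
Why: Base-catalysed Henry (nitroaldol) addition to a non-enolisable aldehyde should give the nitro alcohol, whose single stereocentre is removed in step 2.

Step 2
Reactants: 3 3,3-dimethoxy-1-nitropropan-2-ol
Product: 4 (E)-3,3-dimethoxy-1-nitroprop-1-ene
Conditions: MsCl, Et3N, CH2Cl2, −20 to 0 °C
Reagents that add atoms: none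
Why: Mesylation and E1cB elimination (Henry dehydration) should give the conjugated nitroalkene as the favoured E isomer.

Step 3
Reactants: 4 (E)-3,3-dimethoxy-1-nitroprop-1-ene; 5 (S)-citronellal
Product: 6 (2R,3R)-3-(dimethoxymethyl)-2-[(2S)-6-methylhept-5-en-2-yl]-4-nitrobutanal
Conditions: (S)-α,α-diphenylprolinol trimethylsilyl ether (10 mol%), 4-nitrophenol (10 mol%), 5 in excess, toluene, 0 °C; used crude
Reagents that add atoms: none
Why: Enamine-mediated asymmetric Michael addition (diarylprolinol silyl ether catalysis): the E enamine of 5 should add from the face not shielded by the catalyst through the open synclinal transition state, which sets C4 and C5 as the syn adduct under catalyst control, the acetal carbon becoming C10 and the nitromethyl carbon C6.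

Step 4
Reactants: 6 nitro aldehyde
Product: 7 (4S,5R,6R)-6-(dimethoxymethyl)-2-methyl-5-[(2S)-6-methylhept-5-en-2-yl]-7-nitrohept-1-en-4-ol
Conditions: (−)-Ipc2BOMe, methallylmagnesium chloride, Et2O, −78 °C to rt; then 6, −78 °C; then ethanolamine, rt
Reagents that add atoms: B-methallyldiisopinocampheylborane CC(=C)CB([C@@H]1C[C@@H]2C[C@H]([C@H]1C)C2(C)C)[C@@H]1C[C@@H]2C[C@H]([C@H]1C)C2(C)C
Why: Brown asymmetric methallylboration through a chair Zimmerman–Traxler transition state: the reagent derived from (+)-α-pinene should deliver the methallyl group to the Si face of the aldehyde under reagent control and so set C3 as S.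

Step 5
Reactants: 7 homoallylic alcohol
Product: 8 tert-butyldimethylsilyl ether of 7
Conditions: TBSCl, imidazole, DMAP (cat.), DMF, 40 °C
Reagents that add atoms: tert-butyldimethylsilyl chloride CC(C)(C)[Si](C)(C)Cl
Why: Standard silylation protects the C3 hydroxyl so that it cannot add to the C6 or C10 carbonyl groups that appear later.

Step 6
Reactants: 8 silyl ether; 9 acrolein
Product: 10 (5R,6R,7S)-7-(tert-butyldimethylsilyloxy)-5-(dimethoxymethyl)-9-methyl-6-[(2S)-6-methylhept-5-en-2-yl]-4-nitrodec-9-enal (both C4 epimers)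
Conditions: DBU (0.1 equiv), MeCN, −20 to 0 °C
Reagents that add atoms: none
Why: Base-catalysed nitronate Michael addition to acrolein builds C7–C9; the hindered surroundings of C6 should stop it at the mono-adduct, and the new C6 stereocentre is erased in step 8.

Step 7
Reactants: 10 nitro aldehyde
Product: 11 (4S,5R,6R)-4-(tert-butyldimethylsilyloxy)-6-(dimethoxymethyl)-2-methyl-5-[(2S)-6-methylhept-5-en-2-yl]-7-nitroundeca-1,10-diene (both C7 epimers)
Conditions: Ph3PCH3Br, KOtBu (3 equiv of ylide), THF, 0 °C; AcOH quench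
Reagents that add atoms: methylenetriphenylphosphorane C=P(c1ccccc1)(c1ccccc1)c1ccccc1
Why: Wittig methylenation of the aldehyde; excess ylide only converts the nitro group into an inert nitronate, which is reprotonated on work-up.

Step 8
Reactants: 11 nitro diene
Product: 13 (6S,7R,8S)-8-(tert-butyldimethylsilyloxy)-6-(dimethoxymethyl)-10-methyl-7-[(2S)-6-methylhept-5-en-2-yl]undeca-1,10-dien-5-one, via sodium nitronate 12 (not isolated)
Conditions: NaOMe, MeOH, 0 °C; then aq. TiCl3, NH4OAc, THF, pH 5–6, rt
Reagents that add atoms: water O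
Why: Reductive Nef reaction: trivalent titanium reduces the nitronate to the imine, which hydrolyses at buffered pH to the C6 ketone without touching the acetal, the silyl ether or the alkenes.

Step 9
Reactants: 13 diene ketone
Product: 14 (Z)-cyclononenone: (3S,4R,5S)-3-(tert-butyldimethylsilyloxy)-5-(dimethoxymethyl)-1-methyl-4-[(2S)-6-methylhept-5-en-2-yl]cyclonon-1(9)-en-6-one (skeleton numbering)
Conditions: second-generation Hoveyda–Grubbs catalyst (10 mol%), 1,4-benzoquinone (20 mol%), toluene (1 mM), 90 °C
Reagents that add atoms: none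
Why: Ring-closing metathesis of the 1,1-disubstituted and the monosubstituted alkene under high dilution should close the nine-membered ring as the less strained Z trisubstituted alkene, the sp2 C6 carbonyl easing transannular strain.

Step 10
Reactants: 14 cyclononenone
Product: 16 enol triflate of 14 (C6–OTf, C6=C7 double bond, C5 and C8 cis on it), via potassium enolate 15 (not isolated)
Conditions: KHMDS, THF, −78 °C; then PhNTf2, −78 to −20 °C
Reagents that add atoms: N-phenylbis(trifluoromethanesulfonimide) O=S(=O)(N(c1ccccc1)S(=O)(=O)C(F)(F)F)C(F)(F)F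
Why: Kinetic deprotonation at the unhindered C7 methylene and O-triflation of the enolate; the ring holds C5 and C8 cis on the new double bond.

Step 11
Reactants: 16 enol triflate
Product: 17 enal acetal: cyclonona-1(9),6-diene with C6–CHO (formyl trans to C8), C5–CH(OMe)2, C3–OTBS (3S,4R,5R,11S)
Conditions: Pd(OAc)2 (5 mol%), dppp (5 mol%), CO (1 atm), Et3SiH, Et3N, DMF, 70 °C
Reagents that add atoms: carbon monoxide [C-]#[O+]
Why: Palladium-catalysed reductive carbonylation (formylation) of the enol triflate: oxidative addition to zerovalent palladium, CO insertion and hydride transfer from the silane should give the enal with the ring-enforced geometry.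

Step 12
Reactants: 17 enal acetal
Product: 18 dialdehyde: cyclonona-1(9),6-diene with C5–CHO (C10) and C6–CHO, C3–OTBS (3S,4R,5R,11S)
Conditions: LiBF4, MeCN/H2O (98:2), rt; used at once
Reagents that add atoms: water O
Why: Mild Lewis-acid-assisted hydrolysis of the dimethyl acetal frees the C10 aldehyde under near-neutral conditions that spare the silyl ether and limit enolisation at C5.

Step 13
Reactants: 18 dialdehyde
Product: 19 bicyclic hydroxy enal: bicyclo[4.3.1]decene with C1 exocyclic methylene, C3–OTBS, C6–CHO on C6=C7, C10–OH syn to the C1–C4 bridge (3S,4R,5R,9R,10S,11S)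
Conditions: Me2AlCl (2.2 equiv), CH2Cl2, −78 to −40 °C
Reagents that add atoms: none
Why: Me2AlCl activates the C10 aldehyde, whose carbon bonds across the ring to C9 of the C1=C9 alkene while a hydrogen of the C1 methyl group passes to oxygen through a six-membered transition state, the Al–Me bonds scavenging protons so that no free cation is left to rearrange. The closest known reaction type is the Lewis-acid-promoted intramolecular carbonyl-ene reaction (the citronellal-to-isopulegol closure), here run transannularly. With respect to the C1=C9 alkene the new bond closes the cyclohexene ring (C5, C6, C7, C8, C9, C10) in a 6-exo mode and the seven-membered ring (C1, C2, C3, C4, C5, C10, C9) in a 7-endo mode. C9 is set by the ring, because the one-carbon bridge can only span C5 and C9 on the same face, so C9 follows from C5; C10 is set by the ene geometry, because the oxygen must sit over the C1 methyl group (cis to H9 in the Z alkene) and so ends up syn to the four-carbon bridge. The step needs attack at C9 and not C1 (charge develops at the tertiary C1), reaction of the C10 aldehyde and not the conjugated C6 formyl group (less electrophilic and held trans to C8), hydrogen transfer from the methyl group and not from C2 (C2 lies on the far side of C1 from the oxygen), and no reaction at the side-chain alkene (it could only close a seven-membered ring and lacks transannular proximity).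

Step 14
Reactants: 19 bicyclic hydroxy enal
Product: 20 diol: 19 with free C3–OH (3S,4R,5R,9R,10S,11S)
Conditions: TBAF, AcOH, THF, 0 °C to rt
Reagents that add atoms: none
Why: Fluoride-mediated cleavage of the silyl ether, buffered with acetic acid to protect the enal, frees the C3 hydroxyl.

Step 15
Reactants: 20 diol
Product: 21 CNP0197379.1, the C3,C10-diacetate
Conditions: Ac2O, pyridine, DMAP (cat.), CH2Cl2, rt
Reagents that add atoms: acetic anhydride CC(=O)OC(C)=O
Why: DMAP-catalysed acylation of both secondary hydroxyl groups gives the diacetate without touching any stereocentre.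

Compound list
1 | 2,2-dimethoxyacetaldehyde | COC(OC)C=O | starting material
2 | nitromethane | C[N+](=O)[O-] | starting material
3 | 3,3-dimethoxy-1-nitropropan-2-ol (racemic) | COC(OC)C(O)C[N+](=O)[O-] | intermediate
4 | (E)-3,3-dimethoxy-1-nitroprop-1-ene | COC(OC)/C=C/[N+](=O)[O-] | intermediate
5 | (S)-citronellal, (3S)-3,7-dimethyloct-6-enal | O=CC[C@@H](C)CCC=C(C)C | starting material
6 | (2R,3R)-3-(dimethoxymethyl)-2-[(2S)-6-methylhept-5-en-2-yl]-4-nitrobutanal | O=C[C@H]([C@@H](C)CCC=C(C)C)[C@@H](C(OC)OC)C[N+](=O)[O-] | intermediate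
7 | (4S,5R,6R)-6-(dimethoxymethyl)-2-methyl-5-[(2S)-6-methylhept-5-en-2-yl]-7-nitrohept-1-en-4-ol | C=C(C)C[C@H](O)[C@H]([C@@H](C)CCC=C(C)C)[C@@H](C(OC)OC)C[N+](=O)[O-] | intermediate
8 | tert-butyldimethylsilyl ether of 7 | C=C(C)C[C@H](O[Si](C)(C)C(C)(C)C)[C@H]([C@@H](C)CCC=C(C)C)[C@@H](C(OC)OC)C[N+](=O)[O-] | intermediate
9 | acrolein (prop-2-enal) | C=CC=O | starting material
10 | (5R,6R,7S)-7-(tert-butyldimethylsilyloxy)-5-(dimethoxymethyl)-9-methyl-6-[(2S)-6-methylhept-5-en-2-yl]-4-nitrodec-9-enal, both C4 epimers | C=C(C)C[C@H](O[Si](C)(C)C(C)(C)C)[C@H]([C@@H](C)CCC=C(C)C)[C@@H](C(OC)OC)C(CCC=O)[N+](=O)[O-] | intermediate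
11 | (4S,5R,6R)-4-(tert-butyldimethylsilyloxy)-6-(dimethoxymethyl)-2-methyl-5-[(2S)-6-methylhept-5-en-2-yl]-7-nitroundeca-1,10-diene, both C7 epimers | C=C(C)C[C@H](O[Si](C)(C)C(C)(C)C)[C@H]([C@@H](C)CCC=C(C)C)[C@@H](C(OC)OC)C(CCC=C)[N+](=O)[O-] | intermediate
12 | sodium nitronate of 11 | C=C(C)C[C@H](O[Si](C)(C)C(C)(C)C)[C@H]([C@@H](C)CCC=C(C)C)[C@@H](C(OC)OC)C(CCC=C)=[N+]([O-])[O-].[Na+] | intermediate (not isolated)
13 | (6S,7R,8S)-8-(tert-butyldimethylsilyloxy)-6-(dimethoxymethyl)-10-methyl-7-[(2S)-6-methylhept-5-en-2-yl]undeca-1,10-dien-5-one | C=C(C)C[C@H](O[Si](C)(C)C(C)(C)C)[C@H]([C@@H](C)CCC=C(C)C)[C@@H](C(OC)OC)C(=O)CCC=C | intermediate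
14 | (Z)-cyclononenone, (3S,4R,5S)-3-(tert-butyldimethylsilyloxy)-5-(dimethoxymethyl)-1-methyl-4-[(2S)-6-methylhept-5-en-2-yl]cyclonon-1(9)-en-6-one (skeleton numbering) | C/C1=C/CCC(=O)[C@H](C(OC)OC)[C@@H]([C@@H](C)CCC=C(C)C)[C@@H](O[Si](C)(C)C(C)(C)C)C1 | intermediate
15 | potassium C6=C7 enolate of 14 | C/C1=C/C/C=C(/[O-])[C@H](C(OC)OC)[C@@H]([C@@H](C)CCC=C(C)C)[C@@H](O[Si](C)(C)C(C)(C)C)C1.[K+] | intermediate (not isolated)
16 | enol triflate of 14 (C6–OTf, C6=C7, C5 and C8 cis) | C/C1=C/C/C=C(/OS(=O)(=O)C(F)(F)F)[C@H](C(OC)OC)[C@@H]([C@@H](C)CCC=C(C)C)[C@@H](O[Si](C)(C)C(C)(C)C)C1 | intermediate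
17 | enal acetal (C6–CHO trans to C8, C5–CH(OMe)2, C3–OTBS; 3S,4R,5R,11S) | C/C1=C/C/C=C(/C=O)[C@H](C(OC)OC)[C@@H]([C@@H](C)CCC=C(C)C)[C@@H](O[Si](C)(C)C(C)(C)C)C1 | intermediate
18 | dialdehyde (C5–CHO and C6–CHO, C3–OTBS; 3S,4R,5R,11S) | C/C1=C/C/C=C(/C=O)[C@H](C=O)[C@@H]([C@@H](C)CCC=C(C)C)[C@@H](O[Si](C)(C)C(C)(C)C)C1 | intermediate
19 | bicyclic hydroxy enal (C1 methylene, C3–OTBS, C6–CHO, C10–OH; 3S,4R,5R,9R,10S,11S) | C=C1C[C@H](O[Si](C)(C)C(C)(C)C)[C@H]([C@@H](C)CCC=C(C)C)[C@@H]2C(C=O)=CC[C@H]1[C@@H]2O | intermediate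
20 | diol (C3–OH, C10–OH; 3S,4R,5R,9R,10S,11S) | C=C1C[C@H](O)[C@H]([C@@H](C)CCC=C(C)C)[C@@H]2C(C=O)=CC[C@H]1[C@@H]2O | intermediate
21 | CNP0197379.1, C3,C10-diacetate (3S,4R,5R,9R,10S,11S) | C=C1C[C@H](OC(C)=O)[C@H]([C@@H](C)CCC=C(C)C)[C@@H]2C(C=O)=CC[C@H]1[C@@H]2OC(C)=O | target

Total step count: 15. Longest linear sequence: 15 steps (from 1 or 2 to 21; 13 steps from 5).

Steps most likely to fail

Step 9 (ring-closing metathesis). Intermolecular cross-metathesis may outrun closure of the strained nine-membered ring, and ruthenium hydride species may shift the terminal alkene and lead to ring-contracted products. The fallback closes the ring by a Nozaki–Hiyama–Kishi reaction; it sets out from 6 and comes back at 14. Aldehyde 6 is 2-bromoallylated at its Si face with the chiral (2-bromoallyl)borane made from (2-bromoallyl)tributylstannane and a 1,2-diphenylethane-1,2-bis(p-toluenesulfonamide) bromoborane, which should give the bromo homoallylic alcohol F1. TBSCl and imidazole give the silyl ether F2, and DBU-catalysed addition to acrolein 9 gives the nitro aldehyde F3. The buffered TiCl3 Nef reaction gives the keto aldehyde F4. CrCl2 with catalytic NiCl2 in DMSO/THF at high dilution joins C1 to C9 chemoselectively at the aldehyde and gives the nine-membered hydroxy ketone F5 with an exocyclic methylene. A reductive 1,3-transposition through the allylic diazene (2-nitrobenzenesulfonylhydrazide, PPh3, DEAD, −30 °C to rt) moves the double bond into the ring and gives 14.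

Step 13 (transannular carbonyl-ene reaction). The 1,4-dialdehyde may epimerise at C5 or cyclodehydrate to a furan before it cyclises, and the Lewis acid may start cationic side reactions at the enal. The fallback runs the same ring closure on a substrate whose only carbonyl group is the C10 aldehyde; it sets out from 17 and comes back at 20. Luche reduction of 17 (NaBH4, CeCl3·7H2O, MeOH) gives the allylic alcohol F6, and silylation gives the bis(silyl ether) F7. LiBF4 in wet MeCN gives the mono-aldehyde F8, and Me2AlCl gives the bicyclic alcohol F9. TBAF gives the triol F10, and MnO2 oxidises only the allylic primary alcohol to give 20.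

Step 11 (reductive carbonylation). The vinylpalladium intermediate may capture hydride before CO inserts, which would simply reduce the triflate, and the skipped diene may isomerise. The fallback introduces the formyl group by a Shapiro reaction; it sets out from 14 and comes back at 17. Ketone 14 is condensed with 2,4,6-triisopropylbenzenesulfonylhydrazide to the sulfonylhydrazone F11. s-BuLi (2.2 equiv, THF, −78 to 0 °C) deprotonates at C7 and generates the C6 vinyllithium, and a DMF quench gives 17.

Further compounds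
F1 | step 9 | (4S,5R,6R)-2-bromo-6-(dimethoxymethyl)-5-[(2S)-6-methylhept-5-en-2-yl]-7-nitrohept-1-en-4-ol | C=C(Br)C[C@H](O)[C@H]([C@@H](C)CCC=C(C)C)[C@@H](C(OC)OC)C[N+](=O)[O-]
F2 | step 9 | tert-butyldimethylsilyl ether of F1 | C=C(Br)C[C@H](O[Si](C)(C)C(C)(C)C)[C@H]([C@@H](C)CCC=C(C)C)[C@@H](C(OC)OC)C[N+](=O)[O-]
F3 | step 9 | acrolein adduct of F2 at C6 (both C6 epimers) | C=C(Br)C[C@H](O[Si](C)(C)C(C)(C)C)[C@H]([C@@H](C)CCC=C(C)C)[C@@H](C(OC)OC)C(CCC=O)[N+](=O)[O-]
F4 | step 9 | keto aldehyde (C6 ketone, C9 aldehyde, 2-bromoallyl on C3) | C=C(Br)C[C@H](O[Si](C)(C)C(C)(C)C)[C@H]([C@@H](C)CCC=C(C)C)[C@@H](C(OC)OC)C(=O)CCC=O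
F5 | step 9 | nine-membered hydroxy ketone (C1 exocyclic methylene, C9–OH both epimers, C6 ketone) | C=C1C[C@H](O[Si](C)(C)C(C)(C)C)[C@H]([C@@H](C)CCC=C(C)C)[C@@H](C(OC)OC)C(=O)CCC1O
F6 | step 13 | allylic alcohol (17 with C6–CH2OH) | C/C1=C/C/C=C(/CO)[C@H](C(OC)OC)[C@@H]([C@@H](C)CCC=C(C)C)[C@@H](O[Si](C)(C)C(C)(C)C)C1
F7 | step 13 | bis(tert-butyldimethylsilyl ether) of F6 | C/C1=C/C/C=C(/CO[Si](C)(C)C(C)(C)C)[C@H](C(OC)OC)[C@@H]([C@@H](C)CCC=C(C)C)[C@@H](O[Si](C)(C)C(C)(C)C)C1
F8 | step 13 | mono-aldehyde (C5–CHO, C6–CH2OTBS, C3–OTBS) | C/C1=C/C/C=C(/CO[Si](C)(C)C(C)(C)C)[C@H](C=O)[C@@H]([C@@H](C)CCC=C(C)C)[C@@H](O[Si](C)(C)C(C)(C)C)C1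
F9 | step 13 | bicyclic alcohol (C10–OH, C6–CH2OTBS, C3–OTBS, C1 methylene) | C=C1C[C@H](O[Si](C)(C)C(C)(C)C)[C@H]([C@@H](C)CCC=C(C)C)[C@@H]2C(CO[Si](C)(C)C(C)(C)C)=CC[C@H]1[C@@H]2O
F10 | step 13 | triol (C3–OH, C10–OH, C6–CH2OH) | C=C1C[C@H](O)[C@H]([C@@H](C)CCC=C(C)C)[C@@H]2C(CO)=CC[C@H]1[C@@H]2O
F11 | step 11 | 2,4,6-triisopropylbenzenesulfonylhydrazone of 14 | C/C1=C/CCC(=NNS(=O)(=O)c2c(C(C)C)cc(C(C)C)cc2C(C)C)[C@H](C(OC)OC)[C@@H]([C@@H](C)CCC=C(C)C)[C@@H](O[Si](C)(C)C(C)(C)C)C1
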